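The earlier runs and the new flask were generated by integration on assumed constants; scatter was added.

The constants of these runs are unknown, but one can be read without a clock: the share of the J used that ends as Q.

| setting | theta | alpha | gamma | flask |
|---|---|---|---|---|
| Z | 3.4 mM | 7.5 mM | 5 mM | 5.0 mM |
| J | 5 mM | 5 mM | 2.5 mM | 5.00 mM |
| remark | run made earlier | run made earlier | run made earlier |  |
| time |  |  |  | 2.5 min |

| run | time / min | Z / % | D / % | Q / % |
|---|---|---|---|---|
| theta | 0.200 | 0 | 38 | 59 |
| theta | 0.333 | 0 | 40 | 61 |
| theta | 0.500 | 0 | 39 | 60 |
| theta | 0.667 | 0 | 40 | 58 |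
| theta | 1.00 | 1 | 38 | 59 |
| theta | 1.50 | 1 | 37 | 58 |
| theta | 2.50 | 0 | 41 | 59 |
| alpha | 0.333 | 23 | 20 | 39 |
| alpha | 0.667 | 19 | 16 | 37 |
| alpha | 1.00 | 17 | 13 | 38 |
| alpha | 1.33 | 14 | 7 | 40 |
| alpha | 2.00 | 13 | 6 | 37 |
| alpha | 2.50 | 12 | 8 | 40 |
| gamma | 0.200 | 46 | 18 | 30 |
| gamma | 0.667 | 38 | 9 | 30 |
| gamma | 1.33 | 36 | 6 | 32 |
| gamma | 2.00 | 34 | 3 | 31 |
| gamma | 2.50 | 32 | 5 | 30 |

(standard deviation of a reading: 1.5 percentage points)

- the numbers in the tables scatter with a standard deviation of 1.5 percentage points
- the reaction counts as stopped when no species that holds the Z changes by six tenths of a point or more over the second half of the time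

- the state of affairs at 2.5 min: stopped, and by what, or still going (J has run out first / all of Z has reacted / it is still moving)
- conversion of Z at 2.5 min
- amount of D at 2.5 min, in percent of the Z charged
- amount of Q at 2.5 min, in percent of the Z charged
- amount of D if the flask were left three thousand times as long, in percent of the Z charged

The Q readings in alpha lie flat within their scatter. The last reads 40% of the Z charged, and the J charge is 66.7% of that Z. If that J is used up, the Q share, Q formed per J used, reads 60.0%; this is the selectivity of the J step. The last gamma reading gives 60.0% from its own charge. The flask charges J equal to Z, so its ceiling for Q reads 60.0% of the Z charged.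

Two chemists accept this ceiling and part over the end.

The first looks at gamma, where Z stands beside D and D sinks from 18% to 5%. She holds that J and Z fall together in the flask, that J gives out first, and that the Z left over drains D.

The second looks at theta, where Z reads 0% and D still reads 41% at 2.50 min. She counts too: every Z that meets D is one Z that J does not get. So in the flask Z gives out first, and J stays over by that amount.

I side with the second. My reckoning puts Q a little under its ceiling and D further under 40.0%, the share left for it.

The forecast took that side, since “Z therefore runs out first, leaving slight excess J”. Its end state is "all of Z has reacted", with conversion 99.8%, D 36.5%, Q 58.5% and 36.5% of D after the long wait.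

The end state of the flask is "all of Z has reacted", with conversion >99.9%, D 34.9%, Q 57.6%, and 34.9% of D after the long wait.

    Z + J → D (k = 80.0 M⁻¹ s⁻¹)
    Z + J → Q (k = 120 M⁻¹ s⁻¹)
    Z + J → L (k = 1.20 M⁻¹ s⁻¹)
    Z + D → E (k = 7.70 M⁻¹ s⁻¹)

Q of 57.6% divided by the Q share puts the J used in the flask at 96.0% of its charge, and at 2.50 min the flask holds 3.5% of its J beside 0% of Z, the limiting reagent. The margin is thin: Z raised alone to 108% of its charge moves D by 5 points. The first chemist's picture belongs to a flask charged with 12 mM of Z. There the Q share times the J per Z gives 25.0%, and Q stands at 24.9% of the Z charged, with J at 0% of its charge, Z at 41.8% and D at 0.0368%.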